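**Plan**
1. Retrosynthesis first cuts the two aryl methyl ethers, then the ArCH2–CH2Ar bond between rings A and B, which is traced back to a CH2–NH–CH2 unit: the 18-membered carbocycle comes from a 19-membered azacyclophane by deletion of its nitrogen atom.
2. The azacycle is opened at the N–CH2 bond on ring A (macrocyclic reductive amination of an amino aldehyde); the C–D ethylene bridge is cut at the ring D–CH bond (Heck), the A–O–D ether by SNAr and the B–O–C ether by Chan–Lam coupling.
3. Forward: the A–D and B–C diaryl ethers are made separately and joined through the C–D bridge, the chain is closed through nitrogen to the 19-membered ring, this ring is contracted to 18 by loss of N2, and the phenols are freed last.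
4. The enabling feature: both carbons flanking the nitrogen are benzylic (the CH2 on ring A ortho to the A–O–D oxygen and the CH2 on ring B para to its oxygen substituent), so the 1,1-diazene gives two stabilised benzyl radicals that stay tied together through rings D and C.
5. Stereochemistry: the target has no stereocentre; the E-alkene of the Heck product and the imine geometry disappear on reduction.

Key step: step 7

Remark: dihydroptychantol A has no stereocentre and the 18-membered ring is taken as conformationally mobile (no separable atropisomers), so no stereocontrol is planned.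

**Step 1**
Reactants: 1 2-fluoro-5-methoxybenzaldehyde; 2 3-bromophenol
Product: 3 2-(3-bromophenoxy)-5-methoxybenzaldehyde
Conditions: K2CO3, DMA, 150 °C
Reagents that add atoms: none
Why: Nucleophilic aromatic substitution (SNAr), in which the ortho-formyl group activates the C–F carbon towards the phenoxide of 2 and fluoride is the preferred leaving group, while the aryl bromide is inert under metal-free conditions.

**Step 2**
Reactants: 3 2-(3-bromophenoxy)-5-methoxybenzaldehyde
Product: 4 2-[2-(3-bromophenoxy)-5-methoxyphenyl]-1,3-dioxolane
Conditions: ethylene glycol, TsOH·H2O (cat.), toluene, reflux, Dean–Stark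
Reagents that add atoms: ethylene glycol, OCCO
Why: Acid-catalysed acetalisation with azeotropic removal of water should mask the aldehyde as a dioxolane that is stable to the basic Heck step and to the hydrogenation.

**Step 3**
Reactants: 5 3-hydroxy-4-methoxybenzonitrile; 6 4-vinylphenylboronic acid
Product: 7 3-(4-ethenylphenoxy)-4-methoxybenzonitrile
Conditions: Cu(OAc)2 (20 mol %), pyridine, 4 Å MS, CH2Cl2, O2 (1 atm), rt
Reagents that add atoms: none
Why: Chan–Lam oxidative O-arylation of a phenol by an arylboronic acid at room temperature should leave the vinyl group and the nitrile untouched, with dioxygen returning the copper to the divalent state.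

**Step 4**
Reactants: 4 2-[2-(3-bromophenoxy)-5-methoxyphenyl]-1,3-dioxolane; 7 3-(4-ethenylphenoxy)-4-methoxybenzonitrile
Product: 8 3-[4-[(E)-2-[3-[2-(1,3-dioxolan-2-yl)-4-methoxyphenoxy]phenyl]ethenyl]phenoxy]-4-methoxybenzonitrile
Conditions: Pd(OAc)2 (5 mol %), P(o-tol)3 (10 mol %), Et3N, DMF, 100 °C
Reagents that add atoms: none
Why: Heck reaction of the aryl bromide with the terminal styrene through zerovalent palladium formed in the flask, in which syn insertion at the unsubstituted alkene carbon and syn β-hydride elimination should give the E-stilbene, the acetal and nitrile being inert to the basic medium.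

**Step 5**
Reactants: 8 the E-stilbene nitrile acetal
Product: 9 [3-[4-[2-[3-[2-(1,3-dioxolan-2-yl)-4-methoxyphenoxy]phenyl]ethyl]phenoxy]-4-methoxyphenyl]methanamine
Conditions: H2 (4 atm), Raney Ni, 7 M NH3 in MeOH, THF, rt
Reagents that add atoms: none
Why: Heterogeneous hydrogenation over Raney Ni should saturate the stilbene C=C and reduce the nitrile to the primary amine, ammonia suppressing secondary-amine formation, while the dioxolane and all aryl ethers are stable.

**Step 6**
Reactants: 9 the primary amine acetal
Product: 12 19-membered azacyclophane (di-O-methyldihydroptychantol A carrying an NH between the benzylic CH2 groups of rings A and B), via amino aldehyde hydrochloride 10 (not isolated), via macrocyclic E-aldimine 11 (not isolated)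
Conditions: 1 M aq HCl, THF, rt; concentrate; slow addition to Et3N, 3 Å MS, CH2Cl2/MeOH (final 1 mM), rt; then NaBH4, 0 °C
Reagents that add atoms: none
Why: Macrocyclic reductive amination in which the acetal is hydrolysed on the ammonium salt so that no imine forms at high concentration, slow neutralisation at high dilution lets the reversible condensation settle on the monomeric 19-membered aldimine, and NaBH4 then fixes it irreversibly as the secondary amine.

**Step 7**
Reactants: 12 the 19-membered azacyclophane
Product: 15 di-O-methyldihydroptychantol A (18-membered bis(bibenzyl) macrocycle), via N-benzyloxy hydrazide adduct 13 (not isolated), via macrocyclic isodiazene 14 (not isolated)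
Conditions: N-(benzyloxy)-N-(pivaloyloxy)-4-(trifluoromethyl)benzamide (1.5 equiv), THF (0.01 M), 45 °C
Reagents that add atoms: none
Why: The secondary amine attacks the electrophilic nitrogen of the anomeric amide with loss of pivalate to give the N-amino-N-benzyloxy amide 13, which undergoes reductive elimination with migration of the benzyloxy group to the acyl carbon to give the 1,1-diazene 14; this expels N2 and the resulting pair of benzyl radicals recombines. The closest known reaction type is the anomeric-amide nitrogen deletion of acyclic and cyclic bis-benzylic secondary amines (dibenzylamine to bibenzyl, benzo-fused azacycles to the contracted carbocycles), here applied to a macrocyclic member of that class. The 18-membered ring is closed by contraction of the 19-membered azacycle, that is by radical–radical recombination of a 1,18-diradical whose ends are held together by the ring A–O–ring D–CH2CH2–ring C–O–ring B chain, so closure stays intramolecular even after the radicals separate. No stereocentre is formed. The selectivity needed is recombination over intermolecular coupling, over tetrazene formation from two isodiazenes, over tautomerisation of the isodiazene to a hydrazone and over hydrogen abstraction from THF; it should be secured by the benzylic character of both C–N bonds (fast N2 loss, persistent radicals that cannot disproportionate), by the tether and by the 0.01 M concentration. Chemoselectivity at nitrogen is secured because the N–H is the only nucleophilic site, both phenols being masked as methyl ethers.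

**Step 8**
Reactants: 15 di-O-methyldihydroptychantol A
Product: 16 dihydroptychantol A
Conditions: BBr3, CH2Cl2, −78 °C to rt; then H2O
Reagents that add atoms: none
Why: BBr3 cleavage of aryl methyl ethers (Lewis-acid activation, then SN2 attack of bromide on methyl) should free both phenols while the diaryl ethers and bibenzyl bridges stay intact.

**Compound list**
1 | 2-fluoro-5-methoxybenzaldehyde | COc1ccc(F)c(C=O)c1 | starting material
2 | 3-bromophenol | Oc1cccc(Br)c1 | starting material
3 | 2-(3-bromophenoxy)-5-methoxybenzaldehyde | COc1ccc(Oc2cccc(Br)c2)c(C=O)c1 | intermediate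
4 | 2-[2-(3-bromophenoxy)-5-methoxyphenyl]-1,3-dioxolane | COc1ccc(Oc2cccc(Br)c2)c(c1)C1OCCO1 | intermediate
5 | 3-hydroxy-4-methoxybenzonitrile | COc1ccc(C#N)cc1O | starting material
6 | 4-vinylphenylboronic acid | OB(O)c1ccc(C=C)cc1 | starting material
7 | 3-(4-ethenylphenoxy)-4-methoxybenzonitrile | COc1ccc(C#N)cc1Oc1ccc(C=C)cc1 | intermediate
8 | 3-[4-[(E)-2-[3-[2-(1,3-dioxolan-2-yl)-4-methoxyphenoxy]phenyl]ethenyl]phenoxy]-4-methoxybenzonitrile | COc1ccc(C#N)cc1Oc1ccc(/C=C/c2cccc(Oc3ccc(OC)cc3C3OCCO3)c2)cc1 | intermediate
9 | [3-[4-[2-[3-[2-(1,3-dioxolan-2-yl)-4-methoxyphenoxy]phenyl]ethyl]phenoxy]-4-methoxyphenyl]methanamine | COc1ccc(CN)cc1Oc1ccc(CCc2cccc(Oc3ccc(OC)cc3C3OCCO3)c2)cc1 | intermediate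
10 | 2-[3-[2-[4-[5-(aminomethyl)-2-methoxyphenoxy]phenyl]ethyl]phenoxy]-5-methoxybenzaldehyde hydrochloride | COc1ccc(C[NH3+])cc1Oc1ccc(CCc2cccc(Oc3ccc(OC)cc3C=O)c2)cc1.[Cl-] | intermediate (not isolated)
11 | 19-membered macrocyclic E-aldimine (ring A–CH=N–CH2–ring B) | COc1ccc2c(c1)/C=N/Cc1ccc(OC)c(c1)Oc1ccc(cc1)CCc1cccc(c1)O2 | intermediate (not isolated)
12 | 19-membered azacyclophane, secondary amine (ring A–CH2–NH–CH2–ring B) | COc1ccc2c(c1)CNCc1ccc(OC)c(c1)Oc1ccc(cc1)CCc1cccc(c1)O2 | intermediate
13 | N-benzyloxy hydrazide adduct: ring nitrogen of 12 bonded to the nitrogen of N-(benzyloxy)-4-(trifluoromethyl)benzamide | COc1ccc2c(c1)CN(N(OCc3ccccc3)C(=O)c3ccc(cc3)C(F)(F)F)Cc1ccc(OC)c(c1)Oc1ccc(cc1)CCc1cccc(c1)O2 | intermediate (not isolated)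
14 | macrocyclic isodiazene (1,1-diazene on the ring nitrogen) | COc1ccc2c(c1)C[N+](=[N-])Cc1ccc(OC)c(c1)Oc1ccc(cc1)CCc1cccc(c1)O2 | intermediate (not isolated)
15 | di-O-methyldihydroptychantol A | COc1ccc2c(c1)CCc1ccc(OC)c(c1)Oc1ccc(cc1)CCc1cccc(c1)O2 | intermediate
16 | dihydroptychantol A | Oc1ccc2c(c1)CCc1ccc(O)c(c1)Oc1ccc(cc1)CCc1cccc(c1)O2 | target

**Count**
Total steps: 8. Longest linear sequence: 7 steps (steps 1, 2, 4, 5, 6, 7, 8).

**Steps most likely to fail**

Step 7. The tethered benzyl radicals may couple between molecules, or the isodiazene may be diverted into tetrazene or hydrazone formation before N2 is lost, so that ring contraction is inefficient.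

Step 6. Condensation between molecules may outrun ring closure, giving cyclic dimers and oligomeric imines, or the aldehyde may be reduced before the imine has formed. The fallback replaces the reversible imine closure by an irreversible sulfonamide alkylation. It sets out from 9: 2-nitrobenzenesulfonyl chloride and Et3N in CH2Cl2 should give the N-nosyl acetal F1. Aqueous HCl in THF should give the N-nosyl aldehyde F2, and NaBH4 in MeOH the N-nosyl benzylic alcohol F3. Intramolecular Fukuyama–Mitsunobu alkylation (PPh3, DEAD, THF/toluene, 2 mM) should give the N-nosyl azacyclophane F4. Thiophenol and K2CO3 in DMF remove the sulfonyl group and return to the route at 12.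

Step 3. Oxidative coupling of the hindered, electron-poor ortho-methoxy phenol may be slow, so that protodeboronation and homocoupling of the boronic acid or polymerisation of the styrene take over. The fallback builds the ether by SNAr and installs the alkene afterwards. It sets out from 5: 4-fluorobenzaldehyde with K2CO3 in DMF at 120 °C should give 3-(4-formylphenoxy)-4-methoxybenzonitrile F5. Wittig methylenation (Ph3PCH3Br, KOtBu, THF, 0 °C) then returns to the route at 7.

**Further compounds**
F1 | step 6 | N-(2-nitrobenzenesulfonyl) derivative of amine 9 | COc1ccc(CNS(=O)(=O)c2ccccc2[N+](=O)[O-])cc1Oc1ccc(CCc2cccc(Oc3ccc(OC)cc3C3OCCO3)c2)cc1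
F2 | step 6 | N-(2-nitrobenzenesulfonyl) amino aldehyde | COc1ccc(CNS(=O)(=O)c2ccccc2[N+](=O)[O-])cc1Oc1ccc(CCc2cccc(Oc3ccc(OC)cc3C=O)c2)cc1
F3 | step 6 | N-(2-nitrobenzenesulfonyl) amino benzylic alcohol | COc1ccc(CNS(=O)(=O)c2ccccc2[N+](=O)[O-])cc1Oc1ccc(CCc2cccc(Oc3ccc(OC)cc3CO)c2)cc1
F4 | step 6 | N-(2-nitrobenzenesulfonyl) derivative of azacyclophane 12 | COc1ccc2c(c1)CN(S(=O)(=O)c3ccccc3[N+](=O)[O-])Cc1ccc(OC)c(c1)Oc1ccc(cc1)CCc1cccc(c1)O2
F5 | step 3 | 3-(4-formylphenoxy)-4-methoxybenzonitrile | COc1ccc(C#N)cc1Oc1ccc(C=O)cc1
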